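The hexasubstituted central benzene ring is disconnected into the four ring carbons of a methoxy(indolyl)cyclobutenedione and the two alkene carbons of an α-indolyl vinyllithium. The key Moore ring expansion exploits the para relationship of the phenol O and the pyran O, the OMe beside the phenol and the two para indol-3-yl groups. Heating a 4-alkenyl-4-hydroxycyclobutenone opens the four-membered ring to a dienylketene, closes the benzene ring by 6π electrocyclisation and, after oxidation, gives a fully substituted prenylquinone. The 2,2-dimethyl-2H-pyran then follows by tautomerisation and oxa-6π closure. The precursor is a racemic cyclobutenone bearing OMe, one N-silylindolyl group and a carbinol carbon carrying the (E)-1-indolyl-5-methylhexa-1,4-dienyl chain.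

Key step: step 6

Assumption: 3-acetylindole, prenyl bromide, 3-bromo-1-(triisopropylsilyl)indole and dimethyl squarate are taken as purchasable, and hydrazone 7 is drawn as its expected (E) isomer (sulfonamide nitrogen on the side of the CH2 chain).

Step 1
Reactants: 1 3-acetylindole
Product: 3 3-acetyl-1-(triisopropylsilyl)indole, via sodium 3-acetylindol-1-ide 2 (not isolated)
Conditions: NaH (1.2 equiv), THF, 0 °C; then iPr3SiCl (1.15 equiv), 0 °C to rt
Reagents that add atoms: triisopropylsilyl chloride CC(C)[Si](Cl)(C(C)C)C(C)C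
Why: N-silylation, in which NaH irreversibly removes the N–H that the 3-acyl group acidifies and the anion is captured at nitrogen by the hindered silyl chloride, giving an N–Si bond that tolerates amide bases and alkyllithiums and shields C2 from metalation.

Step 2
Reactants: 3 3-acetyl-1-(triisopropylsilyl)indole; 4 prenyl bromide (1-bromo-3-methylbut-2-ene)
Product: 6 5-methyl-1-[1-(triisopropylsilyl)indol-3-yl]hex-4-en-1-one, via lithium ketone enolate 5 (not isolated)
Conditions: LiN(iPr)2 (1.05 equiv), THF, −78 °C; then 4 (1.1 equiv), −78 to 0 °C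
Reagents that add atoms: none
Why: Kinetic lithium enolate alkylation (SN2), in which the methyl group is the only enolisable site and the reactive allylic bromide is attacked at its primary carbon, low temperature and near-stoichiometric base favouring mono-C-alkylation.

Step 3
Reactants: 6 5-methyl-1-[1-(triisopropylsilyl)indol-3-yl]hex-4-en-1-one
Product: 7 (E)-2,4,6-triisopropylbenzenesulfonyl hydrazone of ketone 6
Conditions: 2,4,6-(iPr)3C6H2SO2NHNH2 (1.1 equiv), cat. PPTS, 4 Å molecular sieves, THF, rt
Reagents that add atoms: 2,4,6-triisopropylbenzenesulfonyl hydrazide CC(C)c1cc(C(C)C)c(S(=O)(=O)NN)c(C(C)C)c1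
Why: Acid-catalysed hydrazone condensation driven by removal of water on the sieves, the mild pyridinium acid sparing the N–Si bond and the isomer with the sulfonamide nitrogen beside the CH2 chain being the less hindered one.

Step 4
Reactants: 8 3-bromo-1-(triisopropylsilyl)indole; 9 dimethyl squarate (3,4-dimethoxycyclobut-3-ene-1,2-dione)
Product: 12 3-methoxy-4-[1-(triisopropylsilyl)indol-3-yl]cyclobut-3-ene-1,2-dione, via 3-lithio-1-(triisopropylsilyl)indole 10 (not isolated), via lithium alkoxide squarate adduct 11 (not isolated)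
Conditions: 8, t-BuLi (2.0 equiv), THF, −78 °C; cannulate into 9 (1.1 equiv), THF, −78 °C; then (CF3CO)2O (1.3 equiv), −78 °C; H2O, −78 °C to rt
Reagents that add atoms: water O
Why: Bromine–lithium exchange gives the 3-lithioindole (the bulky silyl group prevents migration of lithium to C2), which adds 1,2 to one squarate carbonyl, after which O-trifluoroacetylation of the alkoxide, ionisation to the methoxy-stabilised cyclobutenyl cation and hydrolysis on work-up expel methanol and restore the dione in the known one-flask squarate-to-cyclobutenedione sequence.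

Step 5
Reactants: 7 (E)-2,4,6-triisopropylbenzenesulfonyl hydrazone of ketone 6; 12 3-methoxy-4-[1-(triisopropylsilyl)indol-3-yl]cyclobut-3-ene-1,2-dione
Product: 14 racemic 4-hydroxy-3-methoxy-4-[(E)-5-methyl-1-[1-(triisopropylsilyl)indol-3-yl]hexa-1,4-dienyl]-2-[1-(triisopropylsilyl)indol-3-yl]cyclobut-2-en-1-one, via α-indolyl vinyllithium 13 (not isolated)
Conditions: 7 (1.3 equiv), n-BuLi (2.0 equiv per 7), THF, −78 °C, then 0 °C until N2 evolution ends; recool to −78 °C, add 12; aq. NH4Cl
Reagents that add atoms: none
Why: Shapiro reaction followed by carbonyl 1,2-addition, in which the base removes N–H and the syn α-CH2 proton, the dianion loses sulfinate and N2 to give vinyllithium 13 with lithium trans to the allylic CH2, and 13 adds with retention to the carbonyl flanked by the small OMe group (the other carbonyl is a vinylogous ester, is shielded by the neighbouring indolyl group and has no Li-chelating OMe neighbour), the carbinol stereocentre forming without control as a racemate that is erased in step 6.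

Step 6
Reactants: 14 racemic 4-hydroxy-4-alkenyl cyclobutenone
Product: 18 2-methoxy-5-(3-methylbut-2-enyl)-3,6-bis[1-(triisopropylsilyl)indol-3-yl]-1,4-benzoquinone, via dienylketene 15 (not isolated), via cyclohexadienone 16 (not isolated), via prenylhydroquinone 17 (not isolated)
Conditions: degassed PhMe, 110 °C, Ar; then Ag2O (2 equiv), rt
Reagents that add atoms: none
Why: Moore rearrangement, in which the C1–C4 σ bond of the cyclobutenone opens in a conrotatory 4π electrocyclic reaction with the donor hydroxyl rotating outward, so that the alkenyl group lies cis to the ketene in 15, the ketene carbon then bonds to the CH terminus of the side-chain alkene to give dienone 16, enolisation aromatises it to hydroquinone 17, and Ag2O dehydrogenates 17 to quinone 18. The closest known reaction type is the thermolysis of 4-alkenyl-4-hydroxycyclobutenones to hydroquinones with oxidation to benzoquinones in the same flask. The only ring closed is the central six-membered carbocycle, by a thermal disrotatory 6π electrocyclisation that joins the former carbonyl carbon to the alkene CH. No stereocentre survives, because the racemic carbinol carbon becomes sp2 on ring opening and the transient CH stereocentre of 16 is lost on enolisation. The step needs outward rotation of OH (secured by the torquoselectivity of an oxygen donor at C4), closure onto the alkene CH (it ends the only hexatriene-type array, carries the hydrogen needed for aromatisation, and the (E) geometry turns the prenyl CH2 away from the forming bond) and the correct substituent pattern (fixed by the connectivity of 14, which puts the ketene-derived oxygen between the dione-derived indolyl carbon and the prenyl carbon and the carbinol-derived oxygen between the OMe carbon and the second indolyl carbon). Degassed solvent protects 17 until the oxidant is added, and Ag2O should leave the N–Si bonds and the prenyl alkene untouched.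

Step 7
Reactants: 18 2-methoxy-5-(3-methylbut-2-enyl)-3,6-bis[1-(triisopropylsilyl)indol-3-yl]-1,4-benzoquinone
Product: 20 7-methoxy-2,2-dimethyl-5,8-bis[1-(triisopropylsilyl)indol-3-yl]-2H-chromen-6-ol, via ortho-quinone methide 19 (not isolated)
Conditions: degassed pyridine, 100 °C, Ar
Reagents that add atoms: none
Why: Base-mediated prototropic tautomerisation followed by oxa-6π electrocyclisation (the known prenylquinone-to-chromenol isomerisation), in which pyridine shifts a proton from the ring-bound CH2, vinylogously acidified by the quinone, to give ortho-quinone methide 19, and only the carbonyl next to the prenyl-bearing carbon can close onto the CMe2 terminus, so that this oxygen becomes the pyran oxygen, the ring enforces the cis alkene and the para oxygen is left as the phenol.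

Step 8
Reactants: 20 7-methoxy-2,2-dimethyl-5,8-bis[1-(triisopropylsilyl)indol-3-yl]-2H-chromen-6-ol
Product: 21 kumbicin C (5,8-di(1H-indol-3-yl)-7-methoxy-2,2-dimethyl-2H-chromen-6-ol)
Conditions: Bu4NF (2.5 equiv), THF, 0 °C to rt, Ar; aq. NH4Cl
Reagents that add atoms: none
Why: Fluoride-mediated N-desilylation, in which fluoride attacks silicon and expels each indolide for protonation on work-up, while the aryl methyl ether, the phenol and the chromene alkene should not respond to fluoride at room temperature.

Compound list
1 | 3-acetylindole | CC(=O)c1c[nH]c2ccccc12 | starting material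
2 | sodium 3-acetylindol-1-ide (not isolated) | CC(=O)c1c[n-]c2ccccc12.[Na+] | intermediate
3 | 3-acetyl-1-(triisopropylsilyl)indole | CC(=O)c1cn([Si](C(C)C)(C(C)C)C(C)C)c2ccccc12 | intermediate
4 | prenyl bromide | CC(C)=CCBr | starting material
5 | lithium enolate of 3 (not isolated) | C=C([O-])c1cn([Si](C(C)C)(C(C)C)C(C)C)c2ccccc12.[Li+] | intermediate
6 | 5-methyl-1-[1-(triisopropylsilyl)indol-3-yl]hex-4-en-1-one | CC(C)=CCCC(=O)c1cn([Si](C(C)C)(C(C)C)C(C)C)c2ccccc12 | intermediate
7 | (E)-2,4,6-triisopropylbenzenesulfonyl hydrazone of 6 | CC(C)=CCC/C(=N\NS(=O)(=O)c1c(C(C)C)cc(C(C)C)cc1C(C)C)c1cn([Si](C(C)C)(C(C)C)C(C)C)c2ccccc12 | intermediate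
8 | 3-bromo-1-(triisopropylsilyl)indole | Brc1cn([Si](C(C)C)(C(C)C)C(C)C)c2ccccc12 | starting material
9 | dimethyl squarate | COC1=C(OC)C(=O)C1=O | starting material
10 | 3-lithio-1-(triisopropylsilyl)indole (not isolated) | [Li]c1cn([Si](C(C)C)(C(C)C)C(C)C)c2ccccc12 | intermediate
11 | racemic lithium 2,3-dimethoxy-4-oxo-1-[1-(triisopropylsilyl)indol-3-yl]cyclobut-2-en-1-olate (not isolated) | COC1=C(OC)C([O-])(c2cn([Si](C(C)C)(C(C)C)C(C)C)c3ccccc23)C1=O.[Li+] | intermediate
12 | 3-methoxy-4-[1-(triisopropylsilyl)indol-3-yl]cyclobut-3-ene-1,2-dione | COC1=C(c2cn([Si](C(C)C)(C(C)C)C(C)C)c3ccccc23)C(=O)C1=O | intermediate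
13 | 5-methyl-1-[1-(triisopropylsilyl)indol-3-yl]hexa-1,4-dien-1-yllithium, lithium trans to the allylic CH2 (not isolated) | [Li]/C(=C/CC=C(C)C)c1cn([Si](C(C)C)(C(C)C)C(C)C)c2ccccc12 | intermediate
14 | racemic 4-hydroxy-3-methoxy-4-[(E)-5-methyl-1-[1-(triisopropylsilyl)indol-3-yl]hexa-1,4-dienyl]-2-[1-(triisopropylsilyl)indol-3-yl]cyclobut-2-en-1-one | COC1=C(c2cn([Si](C(C)C)(C(C)C)C(C)C)c3ccccc23)C(=O)C1(O)/C(c1cn([Si](C(C)C)(C(C)C)C(C)C)c2ccccc12)=C/CC=C(C)C | intermediate
15 | (3Z,5E)-dienylketene: 4-hydroxy-3-methoxy-8-methyl-2,5-bis[1-(triisopropylsilyl)indol-3-yl]nona-1,3,5,7-tetraen-1-one (not isolated) | O=C=C(c1cn([Si](C(C)C)(C(C)C)C(C)C)c2ccccc12)/C(OC)=C(O)\C(c1cn([Si](C(C)C)(C(C)C)C(C)C)c2ccccc12)=C\CC=C(C)C | intermediate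
16 | racemic 4-hydroxy-3-methoxy-6-(3-methylbut-2-enyl)-2,5-bis[1-(triisopropylsilyl)indol-3-yl]cyclohexa-2,4-dien-1-one (not isolated) | COC1=C(c2cn([Si](C(C)C)(C(C)C)C(C)C)c3ccccc23)C(=O)C(CC=C(C)C)C(c2cn([Si](C(C)C)(C(C)C)C(C)C)c3ccccc23)=C1O | intermediate
17 | 2-methoxy-5-(3-methylbut-2-enyl)-3,6-bis[1-(triisopropylsilyl)indol-3-yl]benzene-1,4-diol (not isolated) | COc1c(O)c(-c2cn([Si](C(C)C)(C(C)C)C(C)C)c3ccccc23)c(CC=C(C)C)c(O)c1-c1cn([Si](C(C)C)(C(C)C)C(C)C)c2ccccc12 | intermediate
18 | 2-methoxy-5-(3-methylbut-2-enyl)-3,6-bis[1-(triisopropylsilyl)indol-3-yl]-1,4-benzoquinone | COC1=C(c2cn([Si](C(C)C)(C(C)C)C(C)C)c3ccccc23)C(=O)C(CC=C(C)C)=C(c2cn([Si](C(C)C)(C(C)C)C(C)C)c3ccccc23)C1=O | intermediate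
19 | (Z)-ortho-quinone methide: 4-hydroxy-3-methoxy-6-(3-methylbut-2-enylidene)-2,5-bis[1-(triisopropylsilyl)indol-3-yl]cyclohexa-2,4-dien-1-one, diene chain cis to the carbonyl (not isolated) | COC1=C(c2cn([Si](C(C)C)(C(C)C)C(C)C)c3ccccc23)C(=O)/C(=C\C=C(C)C)C(c2cn([Si](C(C)C)(C(C)C)C(C)C)c3ccccc23)=C1O | intermediate
20 | 7-methoxy-2,2-dimethyl-5,8-bis[1-(triisopropylsilyl)indol-3-yl]-2H-chromen-6-ol | COc1c(O)c(-c2cn([Si](C(C)C)(C(C)C)C(C)C)c3ccccc23)c2c(c1-c1cn([Si](C(C)C)(C(C)C)C(C)C)c3ccccc13)OC(C)(C)C=C2 | intermediate
21 | kumbicin C | COc1c(O)c(-c2c[nH]c3ccccc23)c2c(c1-c1c[nH]c3ccccc13)OC(C)(C)C=C2 | target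

Total step count: 8. Longest linear sequence: 7 steps (steps 1, 2, 3, 5, 6, 7 and 8, from 3-acetylindole); step 4 is the one-step second branch.

Steps most likely to fail

1. Step 5. The carbonyl addition may lose site selectivity. Lone-pair donation from the indole nitrogen through C3 lowers the electrophilicity of the intended carbonyl, so attack at the vinylogous ester carbonyl can compete and would lead to a quinone with meta indoles. Part of the vinyllithium may also be protonated before it adds. The fallback sets out from 12 and exchanges the silyl group for an electron-withdrawing carbamate, so that the heteroaryl group behaves like an ordinary aryl group, for which addition next to the alkoxy-bearing carbon is the rule. Bu4NF buffered with AcOH in THF at 0 °C should give 3-(1H-indol-3-yl)-4-methoxycyclobut-3-ene-1,2-dione F1, and Boc2O with cat. DMAP in MeCN the N-Boc dione F2. Addition of vinyllithium 13 at −78 °C then gives the mixed carbamate/silyl cyclobutenone F3. Thermolysis in toluene with Ag2O oxidation gives the mixed carbamate/silyl quinone F4, and hot pyridine the mixed carbamate/silyl chromenol F5. Bu4NF in THF followed by K2CO3 in MeOH at 40 °C removes both nitrogen groups, and the sequence comes back to the route at 21.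

2. Step 3. The condensation may be slow and incomplete, because the ketone is a vinylogous amide, while the sulfonyl hydrazide decomposes on long standing or warming and the acid slowly erodes the N–Si bond. The fallback sets out from 6 and reaches the same organolithium through a vinyl iodide. N2H4·H2O with Et3N in EtOH should give the small, readily formed hydrazone F6. The Barton vinyl iodide synthesis (I2, tetramethylguanidine, THF, 0 °C) converts it into (E)-3-(1-iodo-5-methylhexa-1,4-dienyl)-1-(triisopropylsilyl)indole F7, expected together with its (Z) isomer. Iodine–lithium exchange (t-BuLi, 2 equiv, THF, −78 °C, retention) comes back to the route at 13. Any geometric isomer carried along is tolerable, because both adducts converge on 17 once the alkene geometry is erased by aromatisation.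

3. Step 7. Proton transfer from the CH2 of a crowded, twisted quinone may be sluggish, and prolonged heating invites redox side reactions of the quinone and aerial oxidation of the chromenol. The fallback sets out from 3 and builds the pyran by phenol–enal annulation instead of quinone isomerisation. Condensation of 3 with the sulfonyl hydrazide gives trisylhydrazone F8. The Shapiro reaction (n-BuLi, 2 equiv) gives 1-[1-(triisopropylsilyl)indol-3-yl]vinyllithium F9, which is added to 12 to give the 4-(1-indolylvinyl)cyclobutenone F10. Thermolysis in degassed toluene without oxidant gives 2-methoxy-3,6-bis[1-(triisopropylsilyl)indol-3-yl]benzene-1,4-diol F11, whose only free ring position is ortho to the hydroxyl that must become the pyran oxygen. Chromenylation with 3-methylbut-2-enal (PhB(OH)2, AcOH, toluene, reflux, Ar) proceeds through ortho C-alkylation, an ortho-quinone methide and oxa-6π closure, and comes back to the route at 20.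

Further compounds
F1 | step 5 | 3-(1H-indol-3-yl)-4-methoxycyclobut-3-ene-1,2-dione | COC1=C(c2c[nH]c3ccccc23)C(=O)C1=O
F2 | step 5 | N-Boc dione: tert-butyl 3-(2-methoxy-3,4-dioxocyclobut-1-enyl)indole-1-carboxylate | COC1=C(c2cn(C(=O)OC(C)(C)C)c3ccccc23)C(=O)C1=O
F3 | step 5 | mixed carbamate/silyl cyclobutenone (racemic analogue of 14 with Boc on the ring-bound indole) | COC1=C(c2cn(C(=O)OC(C)(C)C)c3ccccc23)C(=O)C1(O)/C(c1cn([Si](C(C)C)(C(C)C)C(C)C)c2ccccc12)=C/CC=C(C)C
F4 | step 5 | mixed carbamate/silyl quinone (analogue of 18 with Boc on the indole next to the OMe carbon) | COC1=C(c2cn(C(=O)OC(C)(C)C)c3ccccc23)C(=O)C(CC=C(C)C)=C(c2cn([Si](C(C)C)(C(C)C)C(C)C)c3ccccc23)C1=O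
F5 | step 5 | mixed carbamate/silyl chromenol (analogue of 20 with Boc on the C8 indole) | COc1c(O)c(-c2cn([Si](C(C)C)(C(C)C)C(C)C)c3ccccc23)c2c(c1-c1cn(C(=O)OC(C)(C)C)c3ccccc13)OC(C)(C)C=C2
F6 | step 3 | (E)-hydrazone of ketone 6 | CC(C)=CCC/C(=N\N)c1cn([Si](C(C)C)(C(C)C)C(C)C)c2ccccc12
F7 | step 3 | (E)-3-(1-iodo-5-methylhexa-1,4-dienyl)-1-(triisopropylsilyl)indole | I/C(=C/CC=C(C)C)c1cn([Si](C(C)C)(C(C)C)C(C)C)c2ccccc12
F8 | step 7 | (E)-2,4,6-triisopropylbenzenesulfonyl hydrazone of 3 | C/C(=N\NS(=O)(=O)c1c(C(C)C)cc(C(C)C)cc1C(C)C)c1cn([Si](C(C)C)(C(C)C)C(C)C)c2ccccc12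
F9 | step 7 | 1-[1-(triisopropylsilyl)indol-3-yl]vinyllithium | [Li]C(=C)c1cn([Si](C(C)C)(C(C)C)C(C)C)c2ccccc12
F10 | step 7 | racemic 4-hydroxy-3-methoxy-2-[1-(triisopropylsilyl)indol-3-yl]-4-[1-[1-(triisopropylsilyl)indol-3-yl]vinyl]cyclobut-2-en-1-one | COC1=C(c2cn([Si](C(C)C)(C(C)C)C(C)C)c3ccccc23)C(=O)C1(O)C(=C)c1cn([Si](C(C)C)(C(C)C)C(C)C)c2ccccc12
F11 | step 7 | 2-methoxy-3,6-bis[1-(triisopropylsilyl)indol-3-yl]benzene-1,4-diol | COc1c(O)c(-c2cn([Si](C(C)C)(C(C)C)C(C)C)c3ccccc23)cc(O)c1-c1cn([Si](C(C)C)(C(C)C)C(C)C)c2ccccc12
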